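A ratio was my first step: the south run's target at 6.0 h, put at 32.2% on the line between its readings at 5.00 h and 8.00 h, over the south-west run's 36.1%, which gives 0.892. You asked for a quick number and guessed that slow substrate would pay. Going from 37 mM to 74 mM of substrate had lowered the percent by 3.9 percentage points, so I froze the south-west curve of percent against time. I treated substrate as pseudo-first-order, each portion following that curve from its own entry.

| flask | substrate | partner | free catalyst | second catalyst | remark | time |
|---|---|---|---|---|---|---|
| south-west | 37 mM | 29.6 mM | 0.37 mM | 0.93 mM | run made earlier |  |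
| east | 37 mM | 29.6 mM | 0.52 mM | 0.93 mM | run made earlier |  |
| north-west | 37 mM | 29.6 mM | 0.81 mM | 0.93 mM | run made earlier |  |
| south | 74 mM | 29.6 mM | 0.37 mM | 0.93 mM | run made earlier |  |
| alpha | 37 mM | 29.6 mM (fed, over 4.0 h) | 0.37 mM | 0.93 mM | all else is in the flask from the start; the feed brings no volume worth counting | 6.0 h |
| beta | 37 mM (in portions, 2, over 4.0 h) | 29.6 mM | 0.37 mM | 0.93 mM | first portion at the start, last at 4.0 h | 6.0 h |
| delta | 37 mM (fed, over 4.0 h) | 29.6 mM | 0.37 mM | 0.93 mM | all else is in the flask from the start; the feed brings no volume worth counting | 6.0 h |
| theta | 37 mM | 29.6 mM | 0.37 mM | 0.93 mM | everything together at the start | 6.0 h |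

- south-west (time / h: target / %): 0.500: 4.1; 1.00: 10.0; 2.50: 23.0; 6.00: 36.1
- east (time / h: target / %): 0.833: 10.2; 2.50: 25.9; 5.00: 37.1; 8.00: 47.4
- north-west (time / h: target / %): 0.500: 7.7; 1.33: 19.8; 3.00: 33.8; 8.00: 52.3
- south (time / h: target / %): 2.00: 17.7; 4.00: 26.3; 5.00: 29.8; 8.00: 37.0

(readings scatter by 0.5 percentage points)

1. the flask that comes out highest in amount of target, in percent of the substrate charged, or "all alike" when all lie within 1.5 percentage points (alpha / beta / delta / theta / all alike)
2. target at the end, in percent of the substrate charged, alpha
3. target at the end, in percent of the substrate charged, beta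
4. target at the end, in percent of the substrate charged, delta
5. target at the end, in percent of the substrate charged, theta



In delta the steady feed and in beta the portions at the start and at 4.0 h both enter on average at 2.00 h. So the mean age, a, came to 4.00 h for each, a being the mean time substrate has spent in the flask by the end. The straight chord between the south-west readings at 2.50 h and 6.00 h put that age at 28.6%, an interpolation and not a reading. It sits low, because the south-west readings bend, climbing more slowly per hour after 2.50 h than before it. Theta, at age 6.0 h, repeats the south-west run and reads 36.1%, which is 7.5 points above the chord. The chord's sag overstates that gap, but I still put theta ahead of your slow substrate. Alpha I left without a number, since partner stood at 29.6 mM in every earlier run.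

The forecast also named theta, with theta 36.1%, alpha 32.5%, delta 28.5% and beta 30%, on the ground that “low early substrate wastes the uninhibited period”. My beta of 28.6% lay below its figure, while my delta matched its figure.

The flasks gave theta 36.1%, the highest, then alpha 32.4%, delta 29.3% and beta 28.2%.

    substrate + free catalyst ⇌ free catalyst + open intermediate (K = 0.750, k = 0.350 M⁻¹ s⁻¹)
    partner + catalyst intermediate → second catalyst + target (k = 0.290 M⁻¹ s⁻¹)
    substrate ⇌ dormant form (K = 4.30, k = 2.90 × 10⁻⁴ s⁻¹)
    second catalyst + open intermediate ⇌ catalyst intermediate (K = 570 M⁻¹, k = 0.480 M⁻¹ s⁻¹)

Alpha, whose substrate had theta's age, stood 3.7 points lower, with a mean partner of 10.3 mM over the first 4.0 h against 23.2 mM in theta. At the age of 4.00 h, the chord's 28.6% lay 0.70 points below delta and 0.40 points above beta.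

Readings and results were computed with constants of no real substance; noise was put on by code.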